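Remark: atoms are numbered C1 (lactone carbonyl), C2, C3 and C4 (ring-fusion carbons), C5, C6 (ether carbon with methyl and chain) and C7–C18 (chain, phenyl on C18), which makes the target (3S,4S,6S). The L-series fructose-type ketone catalyst of step 4, the mirror image of the common D-fructose-derived one, is assumed to be obtainable.

## Analysis of the target

Plakortone L (19) is a cis-fused 2,6-dioxabicyclo[3.3.0]octan-3-one. A γ-lactone ring (O–C1–C2–C3–C4) and a tetrahydrofuran ring (O1–C3–C4–C5–C6) share the C3–C4 bond. C4 and C6 are fully substituted, each with a methyl group, and C6 also carries the unbranched, unfunctionalised C7–C18 chain that ends in a phenyl ring. The three stereocentres C3, C4 and C6 are all S. The ring fusion is necessarily cis, and at C6 the chain lies on the convex face (cis to the C4 methyl and the C3 hydrogen) while the C6 methyl points into the concave face toward the lactone. The only sensitive function is the β-alkoxy γ-lactone, which strong base can open or push into β-elimination of the C3 oxygen. The difficulty lies in two tetrasubstituted, oxygen-bearing carbons in a 1,3-relationship, and above all in C6, where a methyl group must be distinguished from a methylene chain with no functional handle nearby. The route rests on C6 being bonded both to the ring oxygen O1 and to chain carbon C7. Removing both bonds leaves a C6=C7 olefin γ to the C3 hydroxyl of a small hydroxy lactone, so ring closure and chain attachment can be one event.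

## Retrosynthetic reasoning

**19 to 18.** No skeletal bond is cut. A C8=C9 double bond is written into the chain, so that C8 becomes an sp2 carbon that can be delivered as an alkenyl electrophile. The olefin is homoallylic to the ether oxygen, so its later hydrogenation cannot cleave a C–O bond. The forward step only has to saturate one disubstituted olefin.

**18 to 9 and 16.** The O1–C6 and C7–C8 bonds are cut together. C6 is the one carbon that carries both the ether oxygen and the chain, so this double cut turns it into the internal carbon of a 1,1-disubstituted olefin. The bicycle falls back to the monocyclic hydroxy lactone 9, with only two adjacent stereocentres, and the achiral alkenyl bromide 16. Cutting C6–C7 alone would need a nucleophile to choose between the faces of a ketone-derived oxocarbenium ion flanked by methyl and methylene. Cutting only a lactone bond would leave C6 to be set in an open or monocyclic precursor. The gain is convergence: one ring, two bonds and the C6 stereocentre in one step. The forward reaction must add the C3 oxygen and C8 across C6=C7 on the face that puts C7 exo, keep the E geometry of 16, and leave the lactone intact.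

**9 to 6 by way of 8.** The lactone O–C4 bond is cut. In 9 the C3 hydroxyl and the C4–O bond are the signature of an epoxide opened with inversion by an internal carboxyl group. The precursor is therefore the cis-3,4-epoxy acid 8, released from its methyl ester 6. Both stereocentres of 9 then come from one epoxide. The forward step must open the epoxide at the tertiary carbon C4 cleanly with inversion.

**6 to 5.** The epoxide oxygen is removed to give the Z-trisubstituted olefin of diene ester 5. The forward step is the only enantioselective one in the route, an asymmetric dioxirane (Shi-type) epoxidation. It must pick the trisubstituted olefin over the 1,1-disubstituted one and the correct face.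

**5 to 4, 2 and 1.** The C6=C7 methylene is traced to the ketone of 4. Keto ester 4, a 1,6-dicarbonyl compound with a Z-trisubstituted olefin between the carbonyls, is what remains when the enol ether double bond of the 1-methoxycyclohexa-1,4-diene 2 is cleaved. Diene 2 is the Birch product of the arene 1. The ring fixes the Z geometry, and 1 supplies C1–C6 and both methyl groups. Methylenation is placed before epoxidation on purpose. With the ketone still present, the epoxide would be a β,γ-epoxy ketone and the lactone a β-acyloxy ketone, both prone to base-induced elimination. The price is that the epoxidation must then distinguish two olefins.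

**16 to 14, 11 and 10.** The C–Br bond of 16 comes from the terminal alkyne 14 by syn hydrometalation and halogenation, which fixes the E geometry. The C18–phenyl bond of 14 is cut to the tosylate 11 of the commercial alkynol 10. The forward step is a copper-catalysed sp3–sp2 coupling at a primary carbon.

## Alternatives that were turned down

**Alternative 1:** Both ring C–O bonds (lactone O–C4 and ether O1–C6) are cut at once. This leads to the open-chain bis-epoxy acid A1, the 3,4:6,7-diepoxide of a (3Z,6E)-dienoic acid that already carries the whole chain.
- Forward key step: acid lets the carboxyl group open the 3,4-epoxide at C4, and the C3 hydroxyl so released opens the 6,7-epoxide at C6, each with inversion, to give the bicyclic 7-hydroxy compound A2.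
- For it: both rings form in one operation, and both quaternary centres are set stereospecifically from epoxide configuration. On this point it is stronger than the chosen route, where C6 depends on a diastereofacial preference.
- Against it: A2 carries a C7 hydroxyl that 19 lacks, so a two-step radical deoxygenation must follow. The full C1–C18 skeleton, with a skipped diene of two trisubstituted olefins of opposite geometry, must be built linearly first. Two reagent-controlled epoxidations are needed. Two tertiary epoxide carbons are exposed to acid at once, which doubles the chance of hydride shift or elimination.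
- Comparison: the chosen route gives up the rigorous control at C6 in exchange for convergence, a single enantioselective step, an achiral chain fragment and a final hydrogenation in place of a deoxygenation.

**Alternative 2:** Only the lactone O–C4 bond is cut. This leads to the 2,5-dihydrofuran acetic acid A3, in which C4=C5 is an olefin; a Claisen-type [3,3] shift earlier in that sequence would place the acetic acid arm on C3.
- Forward key step: an electrophilic iodine source activates C4=C5 and the carboxylate closes onto C4 (5-exo) to give the iodo lactone A4, from which the iodine must be removed reductively.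
- For it: the tether guarantees the cis ring fusion and the configuration of C4, and attack goes to the more substituted olefin carbon. This is stronger than the epoxide opening of step 5, where a tertiary carbon under acid could in principle ionise.
- Against it: C6 must already be present in A3 as a quaternary stereocentre in a defined relationship to C3 across the ring oxygen, so the hardest problem is moved into the synthesis of A3 and not solved by the key step. The chain is carried through a linear sequence. The C5 iodine is not in the target and costs a dehalogenation. Iodonium formation next to the fully substituted C6 should be slow.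
- Comparison: the chosen route sets C6 in the same step that attaches the chain and introduces no atom that is later removed.

**Alternative 3:** Three bonds are cut (O1–C6, C5–C6 and O–C4). This leads to the bis-silylated (S)-hydroxy acid A5 and the ynone A6.
- Forward key step: a silyl triflate Lewis acid condenses the silyl ether oxygen with the ketone to a C6 oxocarbenium ion, the isopropenyl olefin attacks it through C5, and the silyl ester traps the C4 cation to give the alkyne A7. Full hydrogenation would finish.
- For it: it is the shortest and most convergent plan, with both rings and two stereocentres from two small fragments in one step. On step economy it is clearly stronger than the chosen route.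
- Against it: the C–C closure forms a five-membered ring with both olefin carbons inside it (5-endo), a poorly disposed geometry. The oxocarbenium ion is flanked by methyl and a rod-like alkynyl group, so its faces differ little and C6 would be weakly controlled. The C3–O bond is allylic and can ionise once its oxygen is part of an oxocarbenium ion, which puts the only pre-set stereocentre at risk. An alkynyl oxocarbenium ion can also react at the remote alkyne carbon.
- Comparison: the chosen route is longer, but each stereocentre has an identifiable control element and its ring closures are of the favoured exo type or enforced by ring size.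

Key step: step 9

## Route

Step 1
Reactants: 1 2,4-dimethylanisole
Product: 2 1-methoxy-2,4-dimethylcyclohexa-1,4-diene
Conditions: Li, NH3 (l), THF, t-BuOH, −78 °C → −33 °C; NH4Cl
Reagents that add atoms: none
Why: Birch reduction of an alkyl anisole protonates the ring carbons ortho and meta to the methoxy group, so the methoxy and both methyl groups stay on olefinic carbons and the unconjugated 1,4-diene should result; no stereocentre is formed.

Step 2
Reactants: 2 1-methoxy-2,4-dimethylcyclohexa-1,4-diene
Product: 4 methyl (3Z)-4-methyl-6-oxohept-3-enoate, via methoxy hydroperoxide 3 (not isolated)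
Conditions: O3 (1 equiv), CH2Cl2/MeOH, pyridine, −78 °C; then Me2S, −78 °C → rt
Reagents that add atoms: ozone, [O-][O+]=O
Why: Selective ozonolysis: electrophilic ozone should attack the tetrasubstituted enol ether much faster than the trisubstituted olefin, so one equivalent cleaves only C1=C2 to the methyl ester and the methyl ketone (the carbonyl oxide is trapped by methanol as 3 and reduced by Me2S). The cis arrangement of the two ring methylenes on the surviving olefin becomes the Z geometry of 4.

Step 3
Reactants: 4 methyl (3Z)-4-methyl-6-oxohept-3-enoate
Product: 5 methyl (3Z)-4,6-dimethylhepta-3,6-dienoate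
Conditions: Zn, CH2Br2, TiCl4, THF, −40 °C → 5 °C (reagent aged); then 4, CH2Cl2, 0 °C → rt
Reagents that add atoms: dibromomethane, BrCBr
Why: Lombardo-type methylenation is non-basic and reacts with ketones but not esters, so the ketone should become the 1,1-disubstituted olefin without moving the β,γ-double bond into conjugation, which a basic phosphorus ylide would risk.

Step 4
Reactants: 5 methyl (3Z)-4,6-dimethylhepta-3,6-dienoate
Product: 6 methyl 2-[(2S,3R)-3-methyl-3-(2-methylprop-2-en-1-yl)oxiran-2-yl]acetate
Conditions: 1,2:4,5-di-O-isopropylidene-β-L-erythro-2,3-hexodiulo-2,6-pyranose (0.3 equiv), Oxone (2KHSO5·KHSO4·K2SO4, limiting), K2CO3, Bu4NHSO4, MeCN/CH2(OMe)2, aq. Na2B4O7–Na2EDTA buffer (pH 10.5), 0 °C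
Reagents that add atoms: potassium peroxymonosulfate (active component of Oxone), [K+].[O-]S(=O)(=O)OO
Why: Shi epoxidation: the chiral dioxirane is electrophilic and hindered, so it should take the more electron-rich trisubstituted olefin in preference to the 1,1-disubstituted one. In the spiro transition state the single olefinic hydrogen on C3 sits next to the catalyst's spiro ketal; with the L-series ketone this exposes the face that gives the (2S,3R)-oxirane (the D-series ketone would give its mirror image).

Step 5
Reactants: 6 methyl 2-[(2S,3R)-3-methyl-3-(2-methylprop-2-en-1-yl)oxiran-2-yl]acetate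
Product: 9 (4S,5S)-4-hydroxy-5-methyl-5-(2-methylprop-2-en-1-yl)oxolan-2-one, via lithium epoxy carboxylate 7 (not isolated), via epoxy acid 8 (not isolated)
Conditions: LiOH, THF/H2O, 0 °C; then aq. NaHSO4 (pH 3), EtOAc, 0 °C → rt
Reagents that add atoms: lithium hydroxide, [Li+].[OH-]
Why: Saponification, then acid-triggered epoxide-opening lactonisation: ester hydrolysis is much faster than α-deprotonation, so the epoxide should survive as carboxylate 7. On acidification the acid 8 opens the epoxide at tertiary C4, the carbon best able to carry positive charge and the only one that gives a five-membered ring, with inversion at C4 and retention at C3. Because the epoxide is cis, inversion at C4 places the C3 hydroxyl cis to the 2-methylallyl arm, which is the (4S,5S) lactone.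

Step 6
Reactants: 10 undec-10-yn-1-ol
Product: 11 undec-10-yn-1-yl 4-methylbenzenesulfonate
Conditions: TsCl, Et3N, 4-(dimethylamino)pyridine (cat.), CH2Cl2, 0 °C → rt
Reagents that add atoms: 4-methylbenzenesulfonyl chloride, Cc1ccc(cc1)S(Cl)(=O)=O
Why: Standard sulfonylation of an unhindered primary alcohol; the terminal alkyne is inert.

Step 7
Reactants: 11 undec-10-yn-1-yl 4-methylbenzenesulfonate
Product: 14 11-phenylundec-1-yne, via magnesium acetylide of the tosylate 12 (not isolated), via magnesium acetylide of the coupled alkyne 13 (not isolated)
Conditions: PhMgBr (2.5 equiv), Li2CuCl4 (5 mol%), THF, −20 °C → rt; aq. NH4Cl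
Reagents that add atoms: phenylmagnesium bromide, Br[Mg]c1ccccc1
Why: Copper-catalysed coupling of a Grignard reagent with a primary tosylate (Kochi type) should form the C18–phenyl bond. The first equivalent of Grignard reagent converts the alkyne C–H into an acetylide that is not alkylated under these conditions and is protonated again on work-up.

Step 8
Reactants: 14 11-phenylundec-1-yne
Product: 16 (E)-1-bromo-11-phenylundec-1-ene, via alkenylzirconocene chloride 15 (not isolated)
Conditions: Cp2Zr(H)Cl, THF, rt; then NBS, 0 °C
Reagents that add atoms: N-bromosuccinimide, BrN1C(=O)CCC1=O
Why: Hydrozirconation adds Zr–H syn across the terminal alkyne with zirconium on the terminal carbon, and bromination of the C–Zr bond goes with retention, so only the E alkenyl bromide is expected.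

Step 9
Reactants: 9 (4S,5S)-4-hydroxy-5-methyl-5-(2-methylprop-2-en-1-yl)oxolan-2-one; 16 (E)-1-bromo-11-phenylundec-1-ene
Product: 18 (3aS,5S,6aS)-5,6a-dimethyl-5-[(2E)-12-phenyldodec-2-en-1-yl]tetrahydrofuro[3,2-b]furan-2(3H)-one, via sodium alkoxide of the lactone 17 (not isolated)
Conditions: Pd2(dba)3 (2.5 mol%), bis[2-(diphenylphosphino)phenyl] ether (5 mol%), NaOt-Bu (1.2 equiv), THF, 65 °C
Reagents that add atoms: none
Why: Oxidative addition of 16 to the zerovalent palladium–bisphosphine complex gives an alkenylpalladium bromide, which exchanges bromide for the C3 alkoxide 17; the 1,1-disubstituted olefin then inserts into the Pd–O bond in a syn fashion, and C(sp3)–C(sp2) reductive elimination joins C7 to C8 with the E geometry of 16 retained. This is the known palladium-catalysed carboetherification of γ-hydroxy alkenes with aryl or alkenyl bromides, which also accepts 1,1-disubstituted olefins. The tetrahydrofuran closes in the 5-exo-trig mode, with oxygen bonding to the internal carbon C6, because only that regiochemistry gives a five-membered ring. C6 is the new stereocentre and is fixed at the insertion step: C7 stays bound to palladium, so C7 and the ligated metal on O1 lie on the same face of the forming ring. If that face were the one next to the C2 methylene on C3, the bisphosphine–palladium unit would be forced into the concave pocket of the lactone; insertion should therefore occur with palladium next to the C3 hydrogen, which puts C7 trans to C2 (exo) and the C6 methyl endo, as in 19. The same bias gives 2,5-trans tetrahydrofurans from simple secondary γ-hydroxy alkenes. The alkylpalladium intermediate has a quaternary β-carbon and no β-hydrogen, so β-hydride elimination cannot divert it. The step also needs alkoxide formation to win over base attack on the lactone, which is why only a slight excess of NaOt-Bu in an aprotic solvent is used.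

Step 10
Reactants: 18 (3aS,5S,6aS)-5,6a-dimethyl-5-[(2E)-12-phenyldodec-2-en-1-yl]tetrahydrofuro[3,2-b]furan-2(3H)-one
Product: 19 plakortone L, (3aS,5S,6aS)-5,6a-dimethyl-5-(12-phenyldodecyl)tetrahydrofuro[3,2-b]furan-2(3H)-one
Conditions: H2 (1 atm), 10% Pd/C, EtOAc, rt
Reagents that add atoms: none
Why: Heterogeneous hydrogenation of an unhindered disubstituted olefin; no C–O bond is allylic or benzylic, the arene is not reduced under these conditions, and no stereocentre is touched.

## Compound list

1 | 2,4-dimethylanisole (1-methoxy-2,4-dimethylbenzene) | COc1ccc(C)cc1C | starting material
2 | 1-methoxy-2,4-dimethylcyclohexa-1,4-diene | COC1=C(C)CC(C)=CC1 | intermediate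
3 | methyl (3Z)-6-hydroperoxy-6-methoxy-4-methylhept-3-enoate (racemic at C6) | COC(=O)C/C=C(/C)CC(C)(OC)OO | intermediate
4 | methyl (3Z)-4-methyl-6-oxohept-3-enoate | COC(=O)C/C=C(/C)CC(C)=O | intermediate
5 | methyl (3Z)-4,6-dimethylhepta-3,6-dienoate | COC(=O)C/C=C(/C)CC(C)=C | intermediate
6 | methyl 2-[(2S,3R)-3-methyl-3-(2-methylprop-2-en-1-yl)oxiran-2-yl]acetate | COC(=O)C[C@@H]1O[C@]1(C)CC(C)=C | intermediate
7 | lithium 2-[(2S,3R)-3-methyl-3-(2-methylprop-2-en-1-yl)oxiran-2-yl]acetate | [Li+].[O-]C(=O)C[C@@H]1O[C@]1(C)CC(C)=C | intermediate
8 | 2-[(2S,3R)-3-methyl-3-(2-methylprop-2-en-1-yl)oxiran-2-yl]acetic acid | OC(=O)C[C@@H]1O[C@]1(C)CC(C)=C | intermediate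
9 | (4S,5S)-4-hydroxy-5-methyl-5-(2-methylprop-2-en-1-yl)oxolan-2-one (hydroxyl cis to the 2-methylallyl group) | C=C(C)C[C@]1(C)OC(=O)C[C@@H]1O | intermediate
10 | undec-10-yn-1-ol | C#CCCCCCCCCCO | starting material
11 | undec-10-yn-1-yl 4-methylbenzenesulfonate | C#CCCCCCCCCCOS(=O)(=O)c1ccc(C)cc1 | intermediate
12 | bromo[11-(4-methylbenzenesulfonyloxy)undec-1-yn-1-yl]magnesium | Br[Mg]C#CCCCCCCCCCOS(=O)(=O)c1ccc(C)cc1 | intermediate
13 | bromo(11-phenylundec-1-yn-1-yl)magnesium | Br[Mg]C#CCCCCCCCCCc1ccccc1 | intermediate
14 | 11-phenylundec-1-yne | C#CCCCCCCCCCc1ccccc1 | intermediate
15 | chlorobis(cyclopentadienyl)[(1E)-11-phenylundec-1-en-1-yl]zirconium | Cl[Zr](/C=C/CCCCCCCCCc1ccccc1)(C1C=CC=C1)C1C=CC=C1 | intermediate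
16 | (E)-1-bromo-11-phenylundec-1-ene | Br/C=C/CCCCCCCCCc1ccccc1 | intermediate
17 | sodium (2S,3S)-2-methyl-2-(2-methylprop-2-en-1-yl)-5-oxooxolan-3-olate | [Na+].C=C(C)C[C@]1(C)OC(=O)C[C@@H]1[O-] | intermediate
18 | (3aS,5S,6aS)-5,6a-dimethyl-5-[(2E)-12-phenyldodec-2-en-1-yl]tetrahydrofuro[3,2-b]furan-2(3H)-one | C[C@]1(C/C=C/CCCCCCCCCc2ccccc2)C[C@]2(C)OC(=O)C[C@@H]2O1 | intermediate
19 | plakortone L, (3aS,5S,6aS)-5,6a-dimethyl-5-(12-phenyldodecyl)tetrahydrofuro[3,2-b]furan-2(3H)-one | C[C@]1(CCCCCCCCCCCCc2ccccc2)C[C@]2(C)OC(=O)C[C@@H]2O1 | target

## Step count and least certain steps

Total step count: 10. Longest linear sequence: 7 (steps 1–5, 9 and 10); the bromide 16 takes 3 steps (6–8).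

**Step 9 (key step).** The most likely failure is base-induced breakdown of the β-hydroxy lactone before catalysis takes over: β-elimination of the C3 oxygen, or lactone opening by tert-butoxide. The second risk is incomplete face selection in the insertion, since the two C6 substituents differ only modestly; Heck-type coupling at the olefin is a further drain. A carbonate base would be the first adjustment inside the same reaction. The fallback changes the approach: it sets out from 9 and separates ring closure from chain attachment. Iodoetherification (I2, NaHCO3, MeCN, 0 °C) should close O1–C6 at the tertiary carbon in the 5-exo mode without any alkoxide, giving (3aS,5R,6aS)-5-(iodomethyl)-5,6a-dimethyltetrahydrofuro[3,2-b]furan-2(3H)-one F1, with the larger iodomethyl group expected on the convex face. A nickel-catalysed reductive cross-electrophile coupling of F1 with 16 (NiI2, 4,4'-di-tert-butyl-2,2'-bipyridine, Mn, DMA, rt) then forms C7–C8 through a C7 radical and returns to the route at 18.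

**Step 4.** The most likely failure is loss of site selection (some epoxidation of the 1,1-disubstituted olefin as conversion rises) or enantioselection below what a three-stereocentre target needs, because the two olefins differ only by one alkyl group and the trisubstituted one is slightly deactivated by the ester. The fallback sets out from 5 and uses a directing group. Reduction (i-Bu2AlH, CH2Cl2, −78 °C) gives (3Z)-4,6-dimethylhepta-3,6-dien-1-ol F2. A hydroxyl-directed vanadium-catalysed asymmetric epoxidation of this homoallylic alcohol (VO(Oi-Pr)3, a chiral C2-symmetric bishydroxamic acid ligand of the antipode that delivers oxygen to the required face, cumene hydroperoxide, toluene) can reach only the C3=C4 olefin and gives 2-[(2S,3R)-3-methyl-3-(2-methylprop-2-en-1-yl)oxiran-2-yl]ethan-1-ol F3. Oxidation of the primary alcohol (PhI(OAc)2, 2,2,6,6-tetramethylpiperidin-1-oxyl, MeCN/H2O) returns to the route at the epoxy acid 8, which lactonises to 9 as in step 5.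

**Step 3.** The most likely failure is migration of the β,γ-double bond into conjugation with the ketone on the Lewis-acidic titanium reagent, or stalling through enolisation of the doubly activated C5 methylene. The fallback sets out from 4 and replaces direct methylenation by Peterson olefination. Addition of Me3SiCH2MgCl/CeCl3 (THF, −78 °C), a weakly basic nucleophile that should take the ketone and spare the ester, gives methyl (3Z)-6-hydroxy-4,6-dimethyl-7-(trimethylsilyl)hept-3-enoate F4. Acid-promoted elimination (BF3·OEt2, CH2Cl2, 0 °C) returns to the route at 5.

**Step 5.** The most likely failure is base-induced isomerisation of the β,γ-epoxy ester to a γ-hydroxy enoate during saponification, or partial ionisation at C4 on acidification, which would erode the C4 configuration or lead to hydride shift. The fallback sets out from 6, avoids base, and uses water as the nucleophile. Dilute HClO4 in THF/H2O (0 °C → rt) should open the epoxide at C4 with inversion to methyl (3S,4S)-3,4-dihydroxy-4,6-dimethylhept-6-enoate F5. Its tertiary hydroxyl then closes onto the ester with retention (warming with a trace of acid) and returns to the route at 9.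

**Step 7.** The most likely failure is sequestration of the copper catalyst by the magnesium acetylide, so that the tosylate is consumed slowly or by halide exchange only. The fallback sets out from 11 and reverses the order of events so that no acetylide is present in the coupling. Hydrozirconation–bromination of 11 (Cp2Zr(H)Cl, THF; NBS) gives (10E)-11-bromoundec-10-en-1-yl 4-methylbenzenesulfonate F6. Copper-catalysed coupling with PhMgBr (Li2CuCl4, THF, −20 °C), where a primary tosylate should react well before an alkenyl bromide, returns to the route at 16.

## Further compounds

F1 | step 9 | (3aS,5R,6aS)-5-(iodomethyl)-5,6a-dimethyltetrahydrofuro[3,2-b]furan-2(3H)-one | C[C@]1(CI)C[C@]2(C)OC(=O)C[C@@H]2O1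
F2 | step 4 | (3Z)-4,6-dimethylhepta-3,6-dien-1-ol | OCC/C=C(/C)CC(C)=C
F3 | step 4 | 2-[(2S,3R)-3-methyl-3-(2-methylprop-2-en-1-yl)oxiran-2-yl]ethan-1-ol | OCC[C@@H]1O[C@]1(C)CC(C)=C
F4 | step 3 | methyl (3Z)-6-hydroxy-4,6-dimethyl-7-(trimethylsilyl)hept-3-enoate (racemic at C6) | COC(=O)C/C=C(/C)CC(C)(O)C[Si](C)(C)C
F5 | step 5 | methyl (3S,4S)-3,4-dihydroxy-4,6-dimethylhept-6-enoate | COC(=O)C[C@H](O)[C@@](C)(O)CC(C)=C
F6 | step 7 | (10E)-11-bromoundec-10-en-1-yl 4-methylbenzenesulfonate | Br/C=C/CCCCCCCCCOS(=O)(=O)c1ccc(C)cc1
A1 | alternative 1 | 2-[(2S,3R)-3-methyl-3-{[(2S,3S)-2-methyl-3-(11-phenylundecyl)oxiran-2-yl]methyl}oxiran-2-yl]acetic acid | OC(=O)C[C@@H]1O[C@]1(C)C[C@]1(C)O[C@H]1CCCCCCCCCCCc1ccccc1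
A2 | alternative 1 | (3aS,5R,6aS)-5-[(1S)-1-hydroxy-12-phenyldodecyl]-5,6a-dimethyltetrahydrofuro[3,2-b]furan-2(3H)-one (7-hydroxy derivative of 19) | C[C@]1([C@@H](O)CCCCCCCCCCCc2ccccc2)C[C@]2(C)OC(=O)C[C@@H]2O1
A3 | alternative 2 | 2-[(2S,5S)-3,5-dimethyl-5-(12-phenyldodecyl)-2,5-dihydrofuran-2-yl]acetic acid | OC(=O)C[C@H]1C(C)=C[C@](C)(CCCCCCCCCCCCc2ccccc2)O1
A4 | alternative 2 | C5-iodo derivative of 19 (6-iodo in fused-ring numbering, iodine trans to the lactone oxygen) | C[C@]1(CCCCCCCCCCCCc2ccccc2)[C@@H](I)[C@]2(C)OC(=O)C[C@@H]2O1
A5 | alternative 3 | trimethylsilyl (3S)-4-methyl-3-(trimethylsilyloxy)pent-4-enoate | C[Si](C)(C)OC(=O)C[C@H](O[Si](C)(C)C)C(C)=C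
A6 | alternative 3 | 14-phenyltetradec-3-yn-2-one | CC(=O)C#CCCCCCCCCCCc1ccccc1
A7 | alternative 3 | (3aS,5R,6aS)-5,6a-dimethyl-5-(12-phenyldodec-1-yn-1-yl)tetrahydrofuro[3,2-b]furan-2(3H)-one (7,8-didehydro analogue of 19) | C[C@]1(C#CCCCCCCCCCCc2ccccc2)C[C@]2(C)OC(=O)C[C@@H]2O1
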